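The target is meso. A mirror plane passes through O1 and the midpoint of C3–C4 of the oxolane ring, and the two aroyl carbonyl carbons form a cis-1,4-diketone with C3 and C4. This unit is read as the ozonolysis product of a 1,2-diarylcyclobutene cis-fused to the oxolane. The key step is a triplet-sensitised [2+2] photocycloaddition of bis[2,4-bis(benzyloxy)phenyl]acetylene to the C3=C4 bond of 2,5-dimethoxy-2,5-dihydrofuran. It makes both carbonyl-carbon–ring-carbon bonds at once and locks C3/C4 cis. The temporary four-membered ring then blocks furan formation and sends both 4-(benzyloxy)phenyl groups to the convex face (C2, C5). Ozonolysis and hydrogenolysis complete the synthesis.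

Key step: step 3

Remark: the target SMILES describes the meso (2R,3R,4S,5S) isomer (2,3-trans, 3,4-cis, 4,5-trans), so only relative configuration has to be controlled.

Step 1
Reactants: 1 4-iodoresorcinol
Product: 2 2,4-bis(benzyloxy)-1-iodobenzene
Conditions: BnBr (2.2 equiv), K2CO3, DMF, rt to 50 °C
Reagents that add atoms: benzyl bromide, BrCc1ccccc1
Why: Williamson ether synthesis, in which both phenoxides formed with K2CO3 are alkylated by the SN2-active benzyl bromide while the aryl iodide stays inert; no stereocentre is involved.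

Step 2
Reactants: 2 2,4-bis(benzyloxy)-1-iodobenzene (2 equiv); 3 acetylene
Product: 5 bis[2,4-bis(benzyloxy)phenyl]acetylene, via terminal arylacetylene 4 (not isolated)
Conditions: acetylene (balloon), PdCl2(PPh3)2 (cat.), CuI (cat.), Et3N, THF, rt to 50 °C
Reagents that add atoms: none
Why: Double Sonogashira coupling, in which the terminal arylacetylene 4 formed first is more reactive than acetylene itself and couples with a second molecule of 2 to give the symmetrical diarylalkyne; no stereocentre is formed.

Step 3
Reactants: 5 bis[2,4-bis(benzyloxy)phenyl]acetylene; 6 2,5-dimethoxy-2,5-dihydrofuran (commercial cis/trans mixture, large excess)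
Product: 7 cis-fused 6,7-bis[2,4-bis(benzyloxy)phenyl]-2,4-dimethoxy-3-oxabicyclo[3.2.0]hept-6-ene (mixture of acetal epimers)
Conditions: 6 (20 equiv, co-solvent), thioxanthen-9-one (10 mol %), CH2Cl2, 405 nm LED, degassed (Ar), rt
Reagents that add atoms: none
Why: Energy transfer from triplet thioxanthone, whose triplet energy lies above that of diarylalkynes, excites only alkyne 5; its triplet adds to the C3=C4 double bond of 6 to give a 1,4-biradical (aryl-conjugated vinyl radical and secondary alkyl radical) that closes after intersystem crossing, so both alkyne carbons, the later carbonyl carbons, become bonded to the two ring carbons in one operation. The closest known reaction types are the intermolecular [2+2] photocycloaddition of diarylacetylenes with cyclic alkenes and cyclic enol ethers, and the energy-transfer alkyne–alkene cycloaddition to cyclobutenes. The four-membered ring is closed by recombination of the 1,4-biradical (formal [2+2]), and only the cis-fused 3-oxabicyclo[3.2.0]hept-6-ene can form because a trans fusion is prohibitively strained. This ring strain controls both new stereocentres (C1 and C5 of the bicycle, later C3 and C4 of the oxolane), while the two acetal centres need no control because both are ionised in step 4. No regiochemical question arises because both partners are symmetrical; the cheap alkene as co-solvent secures cross-addition over alkyne decay or self-reaction, and 405 nm light, absorbed by the sensitiser alone, keeps 7 out of the singlet stilbene-type photocyclisation.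

Step 4
Reactants: 7 bicyclic bis-acetal; 8 4-(benzyloxy)phenylmagnesium bromide (commercial THF solution)
Product: 10 meso exo,exo-2,4-bis[4-(benzyloxy)phenyl]-6,7-bis[2,4-bis(benzyloxy)phenyl]-3-oxabicyclo[3.2.0]hept-6-ene, via bis(alpha-bromo ether) 9 (not isolated)
Conditions: TMSBr (2.2 equiv), CH2Cl2, −40 °C; then 8 (3 equiv), THF, −78 to 0 °C
Reagents that add atoms: bromotrimethylsilane, C[Si](C)(C)Br (supplies the bromine atoms of intermediate 9; none of its atoms remain in 10)
Why: Acetal-to-α-bromo-ether exchange followed by Grignard substitution of the α-halo ether (the classical 2-halooxolane/aryl-Grignard coupling known from C-aryl furanosides) runs through oxocarbenium ions that are attacked on the cis-bicyclo[3.2.0] frame from the convex exo face anti to the cyclobutene, so each new stereocentre carries its aryl group trans to the neighbouring ring-fusion bond and the two aryl groups end up cis to each other, which is also the thermodynamically preferred arrangement.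

Step 5
Reactants: 10 exo,exo-diaryl bicycle
Product: 12 hexabenzyl ether of the target, [(2R,3R,4S,5S)-2,5-bis[4-(benzyloxy)phenyl]oxolane-3,4-diyl]bis{[2,4-bis(benzyloxy)phenyl]methanone} (meso), via ozonide 11 (not isolated)
Conditions: O3 (1 equiv, Sudan III end point), CH2Cl2, −78 °C; then PPh3, −78 °C to rt
Reagents that add atoms: ozone, [O-][O+]=O
Why: In this ozonolysis (Criegee mechanism) the strained, tetrasubstituted, electron-rich stilbene-type C6=C7 bond is by far the most ozonophilic site and is cleaved through the intramolecular ozonide, which PPh3 reduces under neutral conditions, so the four stereocentres stay untouched and the kinetically locked 3,4-cis relation never meets acid or base.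

Step 6
Reactants: 12 hexabenzyl ether
Product: 13 target, [(2R,3R,4S,5S)-2,5-bis(4-hydroxyphenyl)oxolane-3,4-diyl]bis[(2,4-dihydroxyphenyl)methanone] (meso)
Conditions: H2 (1 atm), 10 % Pd/C, EtOAc/MeOH, rt, stopped when hydrogen uptake ends
Reagents that add atoms: none
Why: Hydrogenolysis of aryl benzyl ethers over Pd/C in neutral medium is much faster than cleavage of the cyclic benzylic ether or reduction of the hydrogen-bonded ortho-hydroxyaryl ketones, and the absence of acid and base leaves the epimerisable C3/C4 and the benzylic C2/C5 unchanged.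

Compound list
1 | 4-iodoresorcinol (4-iodobenzene-1,3-diol) | Oc1ccc(I)c(O)c1 | starting material
2 | 2,4-bis(benzyloxy)-1-iodobenzene | Ic1ccc(OCc2ccccc2)cc1OCc1ccccc1 | intermediate
3 | acetylene | C#C | starting material
4 | 2,4-bis(benzyloxy)-1-ethynylbenzene (not isolated) | C#Cc1ccc(OCc2ccccc2)cc1OCc1ccccc1 | intermediate
5 | bis[2,4-bis(benzyloxy)phenyl]acetylene | C(#Cc1ccc(OCc2ccccc2)cc1OCc1ccccc1)c1ccc(OCc2ccccc2)cc1OCc1ccccc1 | intermediate
6 | 2,5-dimethoxy-2,5-dihydrofuran (cis/trans mixture) | COC1C=CC(OC)O1 | starting material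
7 | cis-fused 6,7-bis[2,4-bis(benzyloxy)phenyl]-2,4-dimethoxy-3-oxabicyclo[3.2.0]hept-6-ene (acetal epimers) | C1(c3ccc(OCc4ccccc4)cc3OCc3ccccc3)=C(c3ccc(OCc4ccccc4)cc3OCc3ccccc3)[C@@H]2C(OC)OC(OC)[C@H]12 | intermediate
8 | 4-(benzyloxy)phenylmagnesium bromide | Br[Mg]c1ccc(OCc2ccccc2)cc1 | starting material
9 | cis-fused 2,4-dibromo-6,7-bis[2,4-bis(benzyloxy)phenyl]-3-oxabicyclo[3.2.0]hept-6-ene (not isolated) | C1(c3ccc(OCc4ccccc4)cc3OCc3ccccc3)=C(c3ccc(OCc4ccccc4)cc3OCc3ccccc3)[C@@H]2C(Br)OC(Br)[C@H]12 | intermediate
10 | meso exo,exo-2,4-bis[4-(benzyloxy)phenyl]-6,7-bis[2,4-bis(benzyloxy)phenyl]-3-oxabicyclo[3.2.0]hept-6-ene (cis ring fusion, both C2/C4 aryl groups on the convex face) | C1(c3ccc(OCc4ccccc4)cc3OCc3ccccc3)=C(c3ccc(OCc4ccccc4)cc3OCc3ccccc3)[C@@H]2[C@@H](c3ccc(OCc4ccccc4)cc3)O[C@@H](c3ccc(OCc4ccccc4)cc3)[C@H]12 | intermediate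
11 | secondary ozonide of 10 (1,2,4-trioxolane bridging the two former alkene carbons; configuration at these two ketal carbons not specified; not isolated) | C12(c4ccc(OCc5ccccc5)cc4OCc4ccccc4)OOC(c4ccc(OCc5ccccc5)cc4OCc4ccccc4)(O1)[C@@H]3[C@@H](c4ccc(OCc5ccccc5)cc4)O[C@@H](c4ccc(OCc5ccccc5)cc4)[C@H]23 | intermediate
12 | [(2R,3R,4S,5S)-2,5-bis[4-(benzyloxy)phenyl]oxolane-3,4-diyl]bis{[2,4-bis(benzyloxy)phenyl]methanone} (meso) | O=C(c1ccc(OCc2ccccc2)cc1OCc1ccccc1)[C@@H]1[C@H](C(=O)c2ccc(OCc3ccccc3)cc2OCc2ccccc2)[C@@H](c2ccc(OCc3ccccc3)cc2)O[C@H]1c1ccc(OCc2ccccc2)cc1 | intermediate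
13 | [(2R,3R,4S,5S)-2,5-bis(4-hydroxyphenyl)oxolane-3,4-diyl]bis[(2,4-dihydroxyphenyl)methanone] (meso) | O=C(c1ccc(O)cc1O)[C@@H]1[C@H](C(=O)c2ccc(O)cc2O)[C@@H](c2ccc(O)cc2)O[C@H]1c1ccc(O)cc1 | target

Total step count: 6. Longest linear sequence: 6 steps (1 → 2 → 5 → 7 → 10 → 12 → 13).

Steps most likely to fail

Step 3 (key step). The triplet alkyne may decay faster than it adds to the unactivated, inductively deactivated double bond of 6. Its vinyl-radical centre may instead abstract hydrogen from an ortho-benzyloxy group. The accumulating cyclobutene may also drain the sensitiser as a triplet quencher.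
- Fallback: a polarity-matched butenolide–alkyne photocycloaddition that forms the same two C–C bonds.
- It sets out from 5. Commercial 5-methoxyfuran-2(5H)-one (COC1OC(=O)C=C1) replaces 6 under sensitised irradiation and should give the racemic cis-fused cyclobutene methoxybutyrolactone F1.
- DIBAL-H at −78 °C reduces it to the lactol F2.
- MeOH/PPTS converts this into the bis-acetal, where the route is rejoined at 7.

Step 4. The basic Grignard reagent may cause loss of HBr from the α-bromo ether towards the ring-fusion carbon, or the second substitution may stall.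
- Fallback: carbonyl addition followed by stereoconvergent cyclodehydration instead of substitution at an oxocarbenium ion.
- It sets out from 7. Mild aqueous acid (1 M HCl, THF) gives the bis-lactol F3.
- Excess 8 at −78 °C opens it to the cis-3,4-bis[aryl(hydroxy)methyl]cyclobutene 1,4-diol F4 (carbinol epimers).
- Catalytic BF3·OEt2 in CH2Cl2 closes the oxolane through the 4-benzyloxybenzyl cation. Reversible ionisation of both benzylic C–O bonds funnels all epimers to the exo,exo isomer, and the route is rejoined at 10.

Step 5. Ozone may attack the resorcinol ether rings or benzylic C–H bonds in competition, or reduction of the hindered tetrasubstituted ozonide may be sluggish.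
- Fallback: dye-sensitised photooxygenation.
- It sets out from 10. Singlet oxygen (O2, tetraphenylporphyrin, visible light, CH2Cl2, −20 °C) leaves alkoxyarenes untouched.
- It should add [2+2] from the exo face to the electron-rich double bond, whose allylic hydrogens sit at the ring fusion and are poorly aligned for an ene reaction, giving the 1,2-dioxetane F5.
- F5 cleaves on warming to room temperature to the diketone, and the route is rejoined at 12.

Further compounds
F1 | step 3 | racemic cis-fused 6,7-bis[2,4-bis(benzyloxy)phenyl]-4-methoxy-3-oxabicyclo[3.2.0]hept-6-en-2-one (acetal centre unassigned) | C1(c3ccc(OCc4ccccc4)cc3OCc3ccccc3)=C(c3ccc(OCc4ccccc4)cc3OCc3ccccc3)[C@@H]2C(=O)OC(OC)[C@H]12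
F2 | step 3 | racemic cis-fused 6,7-bis[2,4-bis(benzyloxy)phenyl]-4-methoxy-3-oxabicyclo[3.2.0]hept-6-en-2-ol (lactol, anomers) | C1(c3ccc(OCc4ccccc4)cc3OCc3ccccc3)=C(c3ccc(OCc4ccccc4)cc3OCc3ccccc3)[C@@H]2C(O)OC(OC)[C@H]12
F3 | step 4 | cis-fused 6,7-bis[2,4-bis(benzyloxy)phenyl]-3-oxabicyclo[3.2.0]hept-6-ene-2,4-diol (bis-lactol, anomers) | C1(c3ccc(OCc4ccccc4)cc3OCc3ccccc3)=C(c3ccc(OCc4ccccc4)cc3OCc3ccccc3)[C@@H]2C(O)OC(O)[C@H]12
F4 | step 4 | cis-3,4-bis{[4-(benzyloxy)phenyl](hydroxy)methyl}-1,2-bis[2,4-bis(benzyloxy)phenyl]cyclobut-1-ene (carbinol epimers) | C1(c3ccc(OCc4ccccc4)cc3OCc3ccccc3)=C(c3ccc(OCc4ccccc4)cc3OCc3ccccc3)[C@H](C(O)c3ccc(OCc4ccccc4)cc3)[C@@H]1C(O)c1ccc(OCc2ccccc2)cc1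
F5 | step 5 | exo-1,2-dioxetane of 10 (O–O bridge on the face of the ring-fusion hydrogens) | [C@]12(c4ccc(OCc5ccccc5)cc4OCc4ccccc4)OO[C@@]1(c4ccc(OCc5ccccc5)cc4OCc4ccccc4)[C@@H]3[C@@H](c4ccc(OCc5ccccc5)cc4)O[C@@H](c4ccc(OCc5ccccc5)cc4)[C@H]23
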